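## Plan

1. Numbering: furanone ring O1, C2 (C=O), C3 (OMe), C4 (aryl), C5 (H, benzyl); the open-chain precursors carry the numbers their atoms end with. ArP = 3-(3-methylbut-2-en-1-yl)-4-(triisopropylsilyloxy)phenyl.
2. Retrosynthesis: the two phenol O–Si bonds are cut last. Then O1–C5 and C4–aryl are cut together, which opens the furanone to an axially chiral 2-methoxy-2,3-dienoic acid and a 4-iodophenyl silyl ether.
3. Enabling feature: ring atoms C3=C4–C5, with the aryl group on C4 and the ring oxygen on C5, are a disguised allene C3=C4=C5. Its central carbon can take the aryl group and its terminus the carboxylate oxygen, so the ring and its only stereocentre come from one chiral axis.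
4. The allene is cut at C3=C4 (ketene plus α-methoxy phosphorus ylide, Wittig reaction), and the prenyl–arene bond is cut back to methyl 3-(4-hydroxyphenyl)propanoate.
5. Forward: prenylation, silylation, saponification; ketene Wittig reaction to the racemic allenoate; saponification; resolution; arylative ring closure (the only ring formed); desilylation.
6. Stereochemistry: resolution of the allenoic acid as its 1-phenylethylammonium salt gives the (S)-axis. The ring closure transfers it to (R)-C5, and buffered desilylation keeps it.

Key step: step 8

Assumption: the enantiomer of 1-phenylethylamine in step 7 can be chosen so that the salt of the (S)-allenoic acid is the less soluble diastereomer.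

## Route

Step 1
Reactants: 1 methyl 3-(4-hydroxyphenyl)propanoate; 2 1-bromo-3-methylbut-2-ene (prenyl bromide)
Product: 4 methyl 3-[4-hydroxy-3-(3-methylbut-2-en-1-yl)phenyl]propanoate, via sodium phenoxide 3 (not isolated)
Conditions: NaH (1.05 equiv), toluene, 0 °C → rt; then 2 (1.1 equiv), rt
Reagents that add atoms: none
Why: Ortho C-alkylation of a phenoxide: as a tight sodium ion pair in toluene, phenoxide 3 is alkylated by the allylic bromide at carbon in preference to oxygen, and because the para position is occupied the prenyl group can only enter next to the hydroxyl group; no stereocentre is formed.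

Step 2
Reactants: 4 methyl 3-[4-hydroxy-3-(3-methylbut-2-en-1-yl)phenyl]propanoate
Product: 5 methyl 3-ArP-propanoate
Conditions: iPr3SiCl, imidazole, DMF, rt
Reagents that add atoms: chlorotriisopropylsilane, CC(C)[Si](Cl)(C(C)C)C(C)C
Why: Silyl ether formation with imidazole as base; the bulky triisopropylsilyl group is chosen because its aryl ether should survive the two saponifications, the acid chloride formation and the palladium step.

Step 3
Reactants: 5 methyl 3-ArP-propanoate
Product: 6 3-ArP-propanoic acid
Conditions: LiOH·H2O, THF/H2O (3:1), rt; then 0.5 M HCl to pH 3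
Reagents that add atoms: lithium hydroxide, [Li+].[OH-]
Why: Saponification of the methyl ester (hydroxide attack at the acyl carbon) at room temperature, conditions that should leave the hindered aryl silyl ether and the prenyl group alone.

Step 4
Reactants: 7 methyl 2,2-dimethoxyacetate
Product: 9 (1,2-dimethoxy-2-oxoethyl)triphenylphosphonium chloride, via methyl 2-chloro-2-methoxyacetate 8 (not isolated)
Conditions: AcCl (1.5 equiv), I2 (1 mol %), neat, 50 °C; volatiles removed; PPh3 (1.0 equiv), CH2Cl2, rt
Reagents that add atoms: acetyl chloride, CC(Cl)=O; triphenylphosphine, c1ccc(cc1)P(c1ccccc1)c1ccccc1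
Why: Acetal to α-chloro ether exchange (acetyl chloride removes one methoxy group as methyl acetate through the oxocarbenium ion) followed by quaternization of triphenylphosphine by the reactive α-chloro ether 8, the usual way to α-alkoxy ester phosphonium salts.

Step 5
Reactants: 6 3-ArP-propanoic acid; 9 (1,2-dimethoxy-2-oxoethyl)triphenylphosphonium chloride
Product: 13 methyl 2-methoxy-5-ArP-penta-2,3-dienoate (racemic), via acid chloride 10 (not isolated), via phosphorus ylide 11 (not isolated), via ketene 12 (not isolated)
Conditions: (a) 6, 1-chloro-N,N,2-trimethylprop-1-en-1-amine (1.1 equiv), CH2Cl2, 0 °C → rt; (b) 9 (1.2 equiv), Et3N (2.5 equiv), CH2Cl2, 0 °C, then the solution of 10 added over 1 h, 0 °C → rt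
Reagents that add atoms: none
Why: Wittig olefination of a ketene: acid chloride 10, made under neutral conditions so that no HCl meets the prenyl group, loses HCl to triethylamine to give ketene 12, whose carbonyl group is olefinated by ylide 11 (from 9 and triethylamine) with loss of Ph3PO, which creates the cumulated C3=C4 bond; the axis forms as the racemate.

Step 6
Reactants: 13 methyl 2-methoxy-5-ArP-penta-2,3-dienoate (racemic)
Product: 14 2-methoxy-5-ArP-penta-2,3-dienoic acid (racemic)
Conditions: LiOH·H2O (1.5 equiv), THF/H2O, 0 °C; then 0.5 M HCl to pH 3, 0 °C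
Reagents that add atoms: lithium hydroxide, [Li+].[OH-]
Why: Saponification at 0 °C; the 2-methoxy group lowers the tendency of the allenoate to take up hydroxide at the central carbon, and the benzylic CH2 protons are not acidified by the ester because their C–H bonds overlap only with the π bond that is orthogonal to the enoate system, so neither isomerization to the 2,4-dienoate nor loss of the silyl ether is expected.

Step 7
Reactants: 14 2-methoxy-5-ArP-penta-2,3-dienoic acid (racemic)
Product: 15 1-phenylethylammonium (S)-2-methoxy-5-ArP-penta-2,3-dienoate (1:1 salt)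
Conditions: 1-phenylethylamine (0.5 equiv, the enantiomer that delivers 15 as the less soluble salt), EtOAc/hexane, 50 °C → 0 °C; recrystallization until the optical rotation no longer changes
Reagents that add atoms: 1-phenylethylamine, CC(N)c1ccccc1
Why: Classical resolution by crystallization of diastereomeric ammonium carboxylates with half an equivalent of amine; the configuration of the axis in the crystalline salt is to be confirmed by X-ray diffraction with the amine as internal reference, and the salt form also keeps the enol-ether allene away from its own free carboxylic acid.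

Step 8
Reactants: 15 1-phenylethylammonium (S)-2-methoxy-5-ArP-penta-2,3-dienoate; 16 tert-butyl(4-iodophenoxy)dimethylsilane
Product: 19 (R)-4-[4-(tert-butyldimethylsilyloxy)phenyl]-3-methoxy-5-(ArP-methyl)furan-2(5H)-one, via arylpalladium iodide 17 (not isolated), via palladated furanone 18 (not isolated)
Conditions: 16 (1.2 equiv), Pd(PPh3)4 (5 mol %), Ag2CO3 (10 mol %), degassed MeCN, 70 °C
Reagents that add atoms: none
Why: Oxidative addition of 16 to zerovalent palladium gives arylpalladium iodide 17, which binds the C4=C5 π bond of the allenoate on the face that carries the methoxy group of C3; the carboxylate oxygen attacks C5 from the opposite face, the only lobe it can reach, with loss of iodide to give the 4-palladated furanone 18, and reductive elimination joins the aryl group to C4 and returns zerovalent palladium. The closest known reaction type is the palladium-catalysed coupling–cyclization of 2,3-allenoic acids or their ammonium salts with aryl iodides to 4-aryl-2(5H)-furanones. The furanone ring closes in the 5-endo-trig mode by O1–C5 bond formation at the allene terminus. The stereocentre C5 is controlled by the chiral axis alone: H and CH2ArP on C5 keep their positions while O1 enters from the carboxylate side, so the (S)-axis becomes (R)-C5. The step needs aryl transfer to the central carbon with oxygen transfer to the terminus (secured by the tethered carboxylate, for which only C5 lies within reach), reaction at the allene in preference to the trisubstituted prenyl alkene (secured by the much higher reactivity of the cumulated π bond towards arylpalladium species), and retention of configuration (served by the ammonium carboxylate as the only base and by the silver co-catalyst, which removes iodide from palladium so that ring closure is fast).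

Step 9
Reactants: 19 (R)-4-[4-(tert-butyldimethylsilyloxy)phenyl]-3-methoxy-5-(ArP-methyl)furan-2(5H)-one
Product: 20 (R)-5-[4-hydroxy-3-(3-methylbut-2-en-1-yl)benzyl]-4-(4-hydroxyphenyl)-3-methoxyfuran-2(5H)-one (the target)
Conditions: Bu4NF (2.5 equiv), AcOH (2.5 equiv), THF, 0 °C
Reagents that add atoms: none
Why: Fluoride-induced cleavage of both aryl silyl ethers by attack at silicon; acetic acid buffers the phenoxides so that C5–H, which is acidic because its removal gives an aromatic 2-oxidofuran, is not epimerized, while the medium stays too weakly acidic to cyclize the ortho-prenylphenol to a chroman.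

## Compound list

1 | methyl 3-(4-hydroxyphenyl)propanoate | COC(=O)CCc1ccc(O)cc1 | starting material
2 | 1-bromo-3-methylbut-2-ene (prenyl bromide) | CC(C)=CCBr | starting material
3 | sodium 4-(3-methoxy-3-oxopropyl)phenoxide | COC(=O)CCc1ccc([O-])cc1.[Na+] | intermediate
4 | methyl 3-[4-hydroxy-3-(3-methylbut-2-en-1-yl)phenyl]propanoate | COC(=O)CCc1ccc(O)c(CC=C(C)C)c1 | intermediate
5 | methyl 3-[3-(3-methylbut-2-en-1-yl)-4-(triisopropylsilyloxy)phenyl]propanoate | COC(=O)CCc1ccc(O[Si](C(C)C)(C(C)C)C(C)C)c(CC=C(C)C)c1 | intermediate
6 | 3-[3-(3-methylbut-2-en-1-yl)-4-(triisopropylsilyloxy)phenyl]propanoic acid | OC(=O)CCc1ccc(O[Si](C(C)C)(C(C)C)C(C)C)c(CC=C(C)C)c1 | intermediate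
7 | methyl 2,2-dimethoxyacetate | COC(OC)C(=O)OC | starting material
8 | methyl 2-chloro-2-methoxyacetate | COC(Cl)C(=O)OC | intermediate
9 | (1,2-dimethoxy-2-oxoethyl)triphenylphosphonium chloride | COC(C(=O)OC)[P+](c1ccccc1)(c1ccccc1)c1ccccc1.[Cl-] | intermediate
10 | 3-[3-(3-methylbut-2-en-1-yl)-4-(triisopropylsilyloxy)phenyl]propanoyl chloride | O=C(Cl)CCc1ccc(O[Si](C(C)C)(C(C)C)C(C)C)c(CC=C(C)C)c1 | intermediate
11 | methyl 2-methoxy-2-(triphenylphosphoranylidene)acetate | COC(C(=O)OC)=P(c1ccccc1)(c1ccccc1)c1ccccc1 | intermediate
12 | 3-[3-(3-methylbut-2-en-1-yl)-4-(triisopropylsilyloxy)phenyl]prop-1-en-1-one (ketene) | O=C=CCc1ccc(O[Si](C(C)C)(C(C)C)C(C)C)c(CC=C(C)C)c1 | intermediate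
13 | methyl 2-methoxy-5-[3-(3-methylbut-2-en-1-yl)-4-(triisopropylsilyloxy)phenyl]penta-2,3-dienoate, racemic | COC(C(=O)OC)=C=CCc1ccc(O[Si](C(C)C)(C(C)C)C(C)C)c(CC=C(C)C)c1 | intermediate
14 | 2-methoxy-5-[3-(3-methylbut-2-en-1-yl)-4-(triisopropylsilyloxy)phenyl]penta-2,3-dienoic acid, racemic | COC(C(=O)O)=C=CCc1ccc(O[Si](C(C)C)(C(C)C)C(C)C)c(CC=C(C)C)c1 | intermediate
15 | 1-phenylethylammonium (S)-2-methoxy-5-[3-(3-methylbut-2-en-1-yl)-4-(triisopropylsilyloxy)phenyl]penta-2,3-dienoate; axis: seen along the allene from the carboxylate end with OMe up and CO2 down, the CH2ArP group points to the right; the amine, a single enantiomer, is drawn without its configuration throughout | COC(C(=O)[O-])=[C@@]=C([H])Cc1ccc(O[Si](C(C)C)(C(C)C)C(C)C)c(CC=C(C)C)c1.CC([NH3+])c1ccccc1 | intermediate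
16 | tert-butyl(4-iodophenoxy)dimethylsilane | CC(C)(C)[Si](C)(C)Oc1ccc(I)cc1 | starting material
17 | iodo[4-(tert-butyldimethylsilyloxy)phenyl]bis(triphenylphosphine)palladium | CC(C)(C)[Si](C)(C)Oc1ccc(cc1)[Pd-2](I)([P+](c1ccccc1)(c1ccccc1)c1ccccc1)[P+](c1ccccc1)(c1ccccc1)c1ccccc1 | intermediate
18 | [4-(tert-butyldimethylsilyloxy)phenyl][(R)-4-methoxy-5-oxo-2-(ArP-methyl)-2,5-dihydrofuran-3-yl]bis(triphenylphosphine)palladium | COC1=C([C@@H](Cc2ccc(O[Si](C(C)C)(C(C)C)C(C)C)c(CC=C(C)C)c2)OC1=O)[Pd-2](c1ccc(O[Si](C)(C)C(C)(C)C)cc1)([P+](c1ccccc1)(c1ccccc1)c1ccccc1)[P+](c1ccccc1)(c1ccccc1)c1ccccc1 | intermediate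
19 | (R)-4-[4-(tert-butyldimethylsilyloxy)phenyl]-3-methoxy-5-[3-(3-methylbut-2-en-1-yl)-4-(triisopropylsilyloxy)benzyl]furan-2(5H)-one | COC1=C(c2ccc(O[Si](C)(C)C(C)(C)C)cc2)[C@@H](Cc2ccc(O[Si](C(C)C)(C(C)C)C(C)C)c(CC=C(C)C)c2)OC1=O | intermediate
20 | (R)-5-[4-hydroxy-3-(3-methylbut-2-en-1-yl)benzyl]-4-(4-hydroxyphenyl)-3-methoxyfuran-2(5H)-one (4-demethoxycarbonyl-2-O-methylbutyrolactone I) | COC1=C(c2ccc(O)cc2)[C@@H](Cc2ccc(O)c(CC=C(C)C)c2)OC1=O | target

## Step count and risks

Total step count: 9. Longest linear sequence: 8 steps (steps 1, 2, 3, 5, 6, 7, 8, 9); step 4 is a one-step side branch.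

Steps most likely to fail:

**Step 7 (resolution).** The two diastereomeric salts may crystallize together or not at all, so that the axis is not enriched. The fallback replaces crystallization by separation on a chiral stationary phase. It sets out from racemic acid 14. Preparative supercritical-fluid chromatography on a cellulose tris(3,5-dimethylphenylcarbamate) phase (CO2/MeOH with a little acetic acid) should separate the enantiomers and give (S)-2-methoxy-5-ArP-penta-2,3-dienoic acid F1. One equivalent of 1-phenylethylamine then converts it into salt 15, where the fallback rejoins the route.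

**Step 8 (arylative ring closure).** Configuration may be lost through reversible addition of palladium and iodide to the allene, or through equilibration of a π-allylpalladium species before the C–O bond forms. The palladated furanone may also be protonated before the aryl group is transferred. The fallback separates ring closure from arylation and sets out from salt 15. Iodolactonization (I2, MeCN, 0 °C) adds the iodonium ion and the carboxylate anti across the C4=C5 bond, with the same geometric transfer of the axis to C5. The prenyl alkene takes up iodine only reversibly. This should give (R)-4-iodo-3-methoxy-5-(ArP-methyl)furan-2(5H)-one F2. Suzuki–Miyaura coupling of this iodide with commercial [4-(tert-butyldimethylsilyloxy)phenyl]boronic acid (Pd(PPh3)4, NaHCO3, 1,2-dimethoxyethane/H2O, 60 °C) should then give 19, where the fallback rejoins the route.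

**Step 5 (ketene Wittig reaction).** C-acylation of ylide 11 by acid chloride 10, or dimerization of ketene 12, may outrun the olefination. The fallback makes the allene by elimination instead of olefination and sets out from acid chloride 10. Claisen-type C-acylation of methyl methoxyacetate (2 equiv, deprotonated with LiN(iPr)2, THF, −78 °C) should give the β-keto ester methyl 2-methoxy-3-oxo-5-ArP-pentanoate F3. O-Sulfonylation of its enolate (LiN(SiMe3)2, Tf2O, THF, −78 °C) should give the enol triflate methyl 2-methoxy-5-ArP-3-(trifluoromethylsulfonyloxy)pent-2-enoate F4. A second equivalent of LiN(SiMe3)2 should remove an allylic CH2 proton next to the triflate-bearing carbon and expel triflate (vinylogous E1cB elimination) to give racemic allenoate 13, where the fallback rejoins the route.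

## Further compounds

F1 | step 7 | (S)-2-methoxy-5-[3-(3-methylbut-2-en-1-yl)-4-(triisopropylsilyloxy)phenyl]penta-2,3-dienoic acid | COC(C(=O)O)=[C@@]=C([H])Cc1ccc(O[Si](C(C)C)(C(C)C)C(C)C)c(CC=C(C)C)c1
F2 | step 8 | (R)-4-iodo-3-methoxy-5-[3-(3-methylbut-2-en-1-yl)-4-(triisopropylsilyloxy)benzyl]furan-2(5H)-one | COC1=C(I)[C@@H](Cc2ccc(O[Si](C(C)C)(C(C)C)C(C)C)c(CC=C(C)C)c2)OC1=O
F3 | step 5 | methyl 2-methoxy-3-oxo-5-[3-(3-methylbut-2-en-1-yl)-4-(triisopropylsilyloxy)phenyl]pentanoate, racemic | COC(=O)C(OC)C(=O)CCc1ccc(O[Si](C(C)C)(C(C)C)C(C)C)c(CC=C(C)C)c1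
F4 | step 5 | methyl 2-methoxy-5-[3-(3-methylbut-2-en-1-yl)-4-(triisopropylsilyloxy)phenyl]-3-(trifluoromethylsulfonyloxy)pent-2-enoate, mixture of double-bond isomers | COC(=O)C(OC)=C(CCc1ccc(O[Si](C(C)C)(C(C)C)C(C)C)c(CC=C(C)C)c1)OS(=O)(=O)C(F)(F)F
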